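The route rests on opening the pyranone ring of unit A (the 7-hydroxy-6-methoxycoumarin) at C4–C4a and O1–C2. It exploits the fact that C4a lies para to the C7 hydroxyl and adjacent to the O1-bearing C8a, which is the most nucleophilic carbon of 4-methoxyresorcinol. C2–C3–C4, whose C3 oxygen is already bonded to C7' of unit B, amounts to a 1,3-dielectrophile. One acid-mediated operation couples the free resorcinol with a scopoletin-derived ethyl 2-aryloxy-3-(dimethylamino)acrylate, expels dimethylamine and ethanol, closes the lactone and gives the unprotected target directly. The precursor comes from scopoletin in two steps, the resorcinol from isovanillin in one telescoped step.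

Key step: step 4

Remark on the chemistry: the OCH2 group of an aryloxyacetate is only weakly CH-acidic. The aminomethylenation therefore uses tert-butoxybis(dimethylamino)methane, which is more reactive than DMF dimethyl acetal. It releases tert-butanol rather than methanol, so the ethyl ester cannot be scrambled. The enamino ester is assumed to form as the Z isomer (NMe2 trans to the ester). This geometry is erased in the key step and does not affect the outcome.

Step 1
Reactants: 1 scopoletin (7-hydroxy-6-methoxy-2H-chromen-2-one); 2 ethyl bromoacetate
Product: 3 ethyl 2-[(6-methoxy-2-oxo-2H-chromen-7-yl)oxy]acetate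
Conditions: K2CO3, acetone, reflux
Reagents that add atoms: none
Why: Williamson ether synthesis, in which the acidic C7 phenol is deprotonated by K2CO3 and displaces bromide from the activated primary halide by SN2, while the lactone is inert to carbonate in an aprotic solvent.

Step 2
Reactants: 3 ethyl 2-[(6-methoxy-2-oxo-2H-chromen-7-yl)oxy]acetate; 4 tert-butoxybis(dimethylamino)methane (Bredereck's reagent)
Product: 5 ethyl (Z)-3-(dimethylamino)-2-[(6-methoxy-2-oxo-2H-chromen-7-yl)oxy]prop-2-enoate
Conditions: 4 (1.5 equiv), DMF, 100 °C, N2; evaporate, triturate
Reagents that add atoms: none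
Why: Bredereck aminomethylenation of an activated methylene, in which the reagent ionises to tert-butoxide and a formamidinium ion, the alkoxide deprotonates the OCH2CO2Et carbon, the enolate adds to the formamidinium carbon and loss of dimethylamine gives the push–pull enamino ester, under conditions that coumarin lactones are known to tolerate in related enaminone formations.

Step 3
Reactants: 6 isovanillin (3-hydroxy-4-methoxybenzaldehyde)
Product: 8 4-methoxyresorcinol (4-methoxybenzene-1,3-diol), via 3-hydroxy-4-methoxyphenyl formate 7 (not isolated)
Conditions: mCPBA, CH2Cl2, 0 °C to rt; Me2S quench of excess peracid, evaporate; then cat. HCl, MeOH, rt, N2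
Reagents that add atoms: mCPBA, OOC(=O)c1cccc(Cl)c1
Why: Baeyer–Villiger (Dakin-type) oxidation, in which the peracid–aldehyde adduct rearranges with migration of the aryl group activated by its para methoxy substituent, and the resulting aryl formate shields the electron-rich ring until the oxidant is destroyed and is then removed by acid-catalysed transesterification under nitrogen.

Step 4
Reactants: 5 ethyl (Z)-3-(dimethylamino)-2-[(6-methoxy-2-oxo-2H-chromen-7-yl)oxy]prop-2-enoate; 8 4-methoxyresorcinol (1.2 equiv, freshly prepared)
Product: 10 7-hydroxy-6-methoxy-3-[(6-methoxy-2-oxo-2H-chromen-7-yl)oxy]-2H-chromen-2-one (target), via acyclic E-cinnamate ester 9 (not isolated)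
Conditions: glacial AcOH (degassed), reflux, N2; cool, dilute with water, filter, recrystallise
Reagents that add atoms: none
Why: Acetic acid protonates the push–pull alkene of 5 at its alpha carbon, and the resulting iminium ion Me2N+=CH–CH(OAr)CO2Et is captured at its CH carbon by C6 of 8 (resorcinol numbering) in an electrophilic aromatic substitution that forms C4–C4a. Acid-assisted departure of dimethylamine from the benzylic position, pushed by the ortho and para hydroxyls through a quinone-methide-type cation that can rotate about the future C3–C4 bond, gives cinnamate 9 and lets its geometric isomers equilibrate. In the E isomer the ester lies beside the ortho hydroxyl, which adds to the ester carbonyl and expels ethanol (O1–C2 bond) in a 6-exo-trig closure of the pyranone ring, an irreversible event that pulls the preceding equilibria forward. The closest known reaction type is the Pechmann-type coumarin synthesis from resorcinols or naphthols and 2-substituted 3-(dimethylamino)acrylates or formylacetates in hot acetic acid, applied here with an aryloxy group as the 2-substituent. No stereocentre arises; the step needs site selectivity on 8, and the substrate supplies it because C6 is activated by one hydroxyl from the para and by the other from the ortho position, whereas C2 is crowded between two hydroxyls and C5 is meta to both. The hydroxyl at C3 of 8 points away from the ester and so should emerge unprotected as the C7 phenol, and the benzo ring of unit B, drained by its own lactone carbonyl, is too poor a nucleophile to intercept the iminium ion.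

Compound list
1 | scopoletin (7-hydroxy-6-methoxy-2H-chromen-2-one) | COc1cc2ccc(=O)oc2cc1O | starting material
2 | ethyl bromoacetate | CCOC(=O)CBr | starting material
3 | ethyl 2-[(6-methoxy-2-oxo-2H-chromen-7-yl)oxy]acetate | CCOC(=O)COc1cc2oc(=O)ccc2cc1OC | intermediate
4 | tert-butoxybis(dimethylamino)methane (Bredereck's reagent) | CC(C)(C)OC(N(C)C)N(C)C | starting material
5 | ethyl (Z)-3-(dimethylamino)-2-[(6-methoxy-2-oxo-2H-chromen-7-yl)oxy]prop-2-enoate | CCOC(=O)/C(Oc1cc2oc(=O)ccc2cc1OC)=C/N(C)C | intermediate
6 | isovanillin (3-hydroxy-4-methoxybenzaldehyde) | COc1ccc(C=O)cc1O | starting material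
7 | 3-hydroxy-4-methoxyphenyl formate | COc1ccc(OC=O)cc1O | intermediate
8 | 4-methoxyresorcinol (4-methoxybenzene-1,3-diol) | COc1ccc(O)cc1O | intermediate
9 | ethyl (E)-3-(2,4-dihydroxy-5-methoxyphenyl)-2-[(6-methoxy-2-oxo-2H-chromen-7-yl)oxy]prop-2-enoate | CCOC(=O)/C(Oc1cc2oc(=O)ccc2cc1OC)=C\c1cc(OC)c(O)cc1O | intermediate
10 | 7-hydroxy-6-methoxy-3-[(6-methoxy-2-oxo-2H-chromen-7-yl)oxy]-2H-chromen-2-one | COc1cc2cc(Oc3cc4oc(=O)ccc4cc3OC)c(=O)oc2cc1O | target

Total step count: 4. Longest linear sequence: 3 (steps 1, 2 and 4); the second branch (steps 3 and 4) is shorter.

Steps most likely to fail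

**Step 4.** C–C bond formation may be slow. Acidolytic loss of the aminomethylene carbon from the enamino ester, or oxidative degradation of the resorcinol in hot acid, could then outrun the annulation.

The fallback sets out from 3 and 8 and returns at 10. It builds the same ring by a Perkin condensation, forming C3–C4 and O1–C2 instead.
- Ester 3 would be saponified (LiOH, THF/H2O, then HCl, which also recloses any opened lactone) to 2-[(6-methoxy-2-oxo-2H-chromen-7-yl)oxy]acetic acid F1.
- Diol 8 would be formylated at its C6 position under Vilsmeier–Haack conditions (POCl3, DMF, MeCN) to 2,4-dihydroxy-5-methoxybenzaldehyde F2.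
- Heating F1 with F2 in Ac2O/Et3N at 110 °C, the classical access to 3-aryloxycoumarins, should give 6-methoxy-3-[(6-methoxy-2-oxo-2H-chromen-7-yl)oxy]-2-oxo-2H-chromen-7-yl acetate F3.
- Methanolysis of the aryl acetate in F3 (cat. HCl, MeOH/THF, reflux) should then give 10.

**Step 2.** Condensation may stay incomplete because of the low CH acidity of the aryloxyacetate. The liberated amine may also open the lactone of unit B.

The fallback sets out from 3 and returns at 5.
- A crossed Claisen formylation (NaH, HCO2Et, THF, 0 °C to rt, acidic work-up that recloses the lactone) should give ethyl (E)-3-hydroxy-2-[(6-methoxy-2-oxo-2H-chromen-7-yl)oxy]prop-2-enoate F4, the chelated enol of the formyl ester.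
- Condensation of F4 with Me2NH·HCl and NaOAc in EtOH at rt should convert the enol into enamino ester 5.

**Step 3.** The peracid may over-oxidise the ring that bears the free phenol, and the diol may be lost by air oxidation during deformylation.

The fallback sets out from 6 and returns at 8.
- The phenol would first be masked (Ac2O, pyridine) as 5-formyl-2-methoxyphenyl acetate F5.
- Baeyer–Villiger oxidation of this less oxidisable ring with mCPBA should give 5-(formyloxy)-2-methoxyphenyl acetate F6.
- Both esters would then be removed together by acid-catalysed methanolysis under nitrogen to give 8.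

Further compounds
F1 | step 4 | 2-[(6-methoxy-2-oxo-2H-chromen-7-yl)oxy]acetic acid | OC(=O)COc1cc2oc(=O)ccc2cc1OC
F2 | step 4 | 2,4-dihydroxy-5-methoxybenzaldehyde | COc1cc(C=O)c(O)cc1O
F3 | step 4 | 6-methoxy-3-[(6-methoxy-2-oxo-2H-chromen-7-yl)oxy]-2-oxo-2H-chromen-7-yl acetate | COc1cc2cc(Oc3cc4oc(=O)ccc4cc3OC)c(=O)oc2cc1OC(C)=O
F4 | step 2 | ethyl (E)-3-hydroxy-2-[(6-methoxy-2-oxo-2H-chromen-7-yl)oxy]prop-2-enoate | CCOC(=O)/C(Oc1cc2oc(=O)ccc2cc1OC)=C\O
F5 | step 3 | 5-formyl-2-methoxyphenyl acetate | COc1ccc(C=O)cc1OC(C)=O
F6 | step 3 | 5-(formyloxy)-2-methoxyphenyl acetate | COc1ccc(OC=O)cc1OC(C)=O
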